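**Plan**

1. Numbering (daucane): C1 = quaternary ring-fusion carbon (CH3); C2, C3 = ring CH2; C4 = isopropyl-bearing sp2 carbon; C5 = sp2 ring-fusion carbon; C6, C7 = CH2; C8 = carbon bearing C14H2O; C9 = ring =CH; C10 = ring CH2 on C1.
2. Cuts: the C14–O ester bond (last step); then, in one operation, C8=C9 (aldol condensation of a C9/C14 dialdehyde) and C1–C10 ([3,3] Claisen shift from an oxygen on C4); before that the C4–isopropyl bond and C5–C6.
3. Enabling feature: C1 is allylic to the C4=C5 double bond of the five-membered ring and carries the two-carbon unit C10–C9. C4=C5–C1–C10–C9(=O) is thus a γ,δ-unsaturated aldehyde (Claisen retron), and C9=C8–C14(=O) is an enal (aldol retron) of the seven-membered ring.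
4. Forward order: the five-membered ring comes from 3-methylcyclopentane-1,2-dione (triflate, B-alkyl Suzuki coupling of the C6–C7–C8–C14 chain); C4 is then made a tertiary carbinol; the seven-membered ring closes last, in the key step.
5. Stereochemistry: a CBS reduction sets the C4–O face; lithiation–borylation replaces H on C4 by isopropyl with oxygen kept on the same face; the Claisen shift relays (S)-C4 to (R)-C1 across one ring face while C4 becomes sp2.

Key step: step 7

Remark: compound 1 is used as its stable enol tautomer; compound 12 forms as a mixture of epimers at sulfur, which is without consequence because sulfur is lost in step 7.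

**Step 1**
Reactants: 1 2-hydroxy-3-methylcyclopent-2-en-1-one
Product: 2 2-methyl-5-oxocyclopent-1-en-1-yl trifluoromethanesulfonate
Conditions: Tf2O, pyridine, CH2Cl2, −78 → 0 °C
Reagents that add atoms: trifluoromethanesulfonic anhydride, O=S(=O)(OS(=O)(=O)C(F)(F)F)C(F)(F)F
Why: O-sulfonylation of the enol of a cyclic 1,2-dione should give the α-triflyloxy enone, an electron-poor vinyl triflate ready for cross-coupling, with no stereocenter involved.

**Step 2**
Reactants: 2 2-methyl-5-oxocyclopent-1-en-1-yl trifluoromethanesulfonate; 3 4,4-diethoxybut-1-ene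
Product: 5 2-(4,4-diethoxybutyl)-3-methylcyclopent-2-en-1-one, via alkylborane 4 (not isolated)
Conditions: 3, 9-BBN, THF, 0 → 23 °C; then 2, PdCl2(dppf), AsPh3, Cs2CO3, DMF/THF/H2O, 23 °C
Reagents that add atoms: none
Why: anti-Markovnikov hydroboration followed by B-alkyl Suzuki–Miyaura coupling with the vinyl triflate should join C5–C6, the acetal being inert to the basic medium.

**Step 3**
Reactants: 5 2-(4,4-diethoxybutyl)-3-methylcyclopent-2-en-1-one
Product: 6 (1R)-2-(4,4-diethoxybutyl)-3-methylcyclopent-2-en-1-ol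
Conditions: (S)-2-methyl-CBS-oxazaborolidine (0.2 equiv), BH3·SMe2, THF, −20 °C
Reagents that add atoms: none
Why: Corey–Bakshi–Shibata reduction, in which the α-substituted alkenyl arm acts as the large group, should deliver hydride to one carbonyl face and set the (R)-carbinol at C4.

**Step 4**
Reactants: 6 (1R)-2-(4,4-diethoxybutyl)-3-methylcyclopent-2-en-1-ol
Product: 7 (1R)-2-(4,4-diethoxybutyl)-3-methylcyclopent-2-en-1-yl N,N-di(propan-2-yl)carbamate
Conditions: iPr2NCOCl, Et3N, CH2Cl2, 40 °C
Reagents that add atoms: N,N-diisopropylcarbamoyl chloride, CC(C)N(C(C)C)C(Cl)=O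
Why: O-carbamoylation of the secondary allylic alcohol installs the directing and leaving group for the next step without touching the stereocenter.

**Step 5**
Reactants: 7 (1R)-2-(4,4-diethoxybutyl)-3-methylcyclopent-2-en-1-yl N,N-di(propan-2-yl)carbamate
Product: 11 (1S)-2-(4,4-diethoxybutyl)-3-methyl-1-(propan-2-yl)cyclopent-2-en-1-ol, via lithiated carbamate 8 (not isolated), via boronate complex 9 (not isolated), via tertiary boronic ester 10 (not isolated)
Conditions: s-BuLi, TMEDA, Et2O, −78 °C; iPrBpin, −78 °C; MgBr2·OEt2, MeOH, −78 → 23 °C; then NaOH, H2O2, THF/H2O, 0 → 23 °C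
Reagents that add atoms: 2-isopropyl-4,4,5,5-tetramethyl-1,3,2-dioxaborolane, CC(C)B1OC(C)(C)C(C)(C)O1; hydrogen peroxide, OO
Why: Hoppe-type α-lithiation and borylation both proceed with retention, the stereospecific 1,2-metallate shift of isopropyl (Aggarwal lithiation–borylation) expels the carbamate with inversion at carbon and the oxidation retains the C–B configuration, so isopropyl replaces H while oxygen returns to the same ring face and (S)-C4 results.

**Step 6**
Reactants: 11 (1S)-2-(4,4-diethoxybutyl)-3-methyl-1-(propan-2-yl)cyclopent-2-en-1-ol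
Product: 12 (1S)-2-(4,4-diethoxybutyl)-3-methyl-1-(propan-2-yl)cyclopent-2-en-1-yl 2-(phenylsulfinyl)ethyl ether (both sulfur epimers)
Conditions: phenyl vinyl sulfoxide, KH (0.2 equiv), THF, 0 → 23 °C
Reagents that add atoms: phenyl vinyl sulfoxide, C=CS(=O)c1ccccc1
Why: base-catalysed oxa-Michael addition of the tertiary alkoxide to the vinyl sulfoxide masks a vinyl ether under purely basic conditions, which the acid-labile tertiary allylic carbinol tolerates, and leaves C4 untouched.

**Step 7**
Reactants: 12 (1S)-2-(4,4-diethoxybutyl)-3-methyl-1-(propan-2-yl)cyclopent-2-en-1-yl 2-(phenylsulfinyl)ethyl ether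
Product: 16 (3aR)-3a-methyl-1-(propan-2-yl)-2,3,3a,4,7,8-hexahydroazulene-6-carbaldehyde, via allyl vinyl ether 13 (not isolated), via Claisen aldehyde 14 (not isolated), via dialdehyde 15 (not isolated)
Conditions: NaHCO3 (buffer), 1,2-dichlorobenzene, 170 °C; then 1 M aq HCl, THF, 23 °C; then piperidine, AcOH, 60 °C (one pot)
Reagents that add atoms: water, O
Why: Heating causes syn-elimination of benzenesulfenic acid to the allyl vinyl ether 13, which undergoes a concerted [3,3] Claisen shift through a boat-like transition state over one face of the cyclopentene, breaking C4–O and making C1–C10 and C4=C5 (closest known type: the sulfoxide-elimination/Claisen tandem of 2-(phenylsulfinyl)ethyl allyl ethers). Aqueous acid then unmasks the C14 aldehyde, and piperidinium acetate effects an enamine-mediated intramolecular aldol condensation of the 1,8-dialdehyde 15 that makes C8=C9 (closest known type: amine-salt cyclisation of dialdehydes to cycloalkene-1-carbaldehydes). The Claisen stage closes no ring; the seven-membered ring closes in the aldol stage in the 7-(enolexo)-exo-trig mode. The only new stereocenter, C1, is set by suprafacial chirality transfer, since the O–C9=C10 bridge can reach C1 only on the ring face that bears the C4–O bond, so (S)-C4 gives (R)-C1 as C4 turns sp2. The step needs regioselection between the two aldehydes, and the quaternary C1 next to C10 should secure it by making C10 a hindered neopentyl nucleophile, so that the unhindered C8 enamine attacks the C9 aldehyde and dehydration fixes C8=C9 in conjugation with C14=O.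

**Step 8**
Reactants: 16 (3aR)-3a-methyl-1-(propan-2-yl)-2,3,3a,4,7,8-hexahydroazulene-6-carbaldehyde
Product: 17 [(3aR)-3a-methyl-1-(propan-2-yl)-2,3,3a,4,7,8-hexahydroazulen-6-yl]methanol
Conditions: NaBH4, CeCl3·7H2O, MeOH, 0 °C
Reagents that add atoms: none
Why: Luche reduction should give clean 1,2-reduction of the enal to the primary allylic alcohol without touching either alkene or C1.

**Step 9**
Reactants: 17 [(3aR)-3a-methyl-1-(propan-2-yl)-2,3,3a,4,7,8-hexahydroazulen-6-yl]methanol; 18 4-hydroxy-3-methoxybenzoic acid (vanillic acid)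
Product: 19 [(3aR)-3a-methyl-1-(propan-2-yl)-2,3,3a,4,7,8-hexahydroazulen-6-yl]methyl 4-hydroxy-3-methoxybenzoate
Conditions: PPh3, DIAD, THF, 0 → 23 °C
Reagents that add atoms: none
Why: Mitsunobu esterification should engage the carboxylic acid, far more acidic than the phenol, in direct displacement at the primary allylic carbon, so the phenol needs no protection and no stereocenter is affected.

**Compound list**

1 | 2-hydroxy-3-methylcyclopent-2-en-1-one (enol form of 3-methylcyclopentane-1,2-dione) | CC1=C(O)C(=O)CC1 | starting material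
2 | 2-methyl-5-oxocyclopent-1-en-1-yl trifluoromethanesulfonate | CC1=C(OS(=O)(=O)C(F)(F)F)C(=O)CC1 | intermediate
3 | 4,4-diethoxybut-1-ene | C=CCC(OCC)OCC | starting material
4 | 9-(4,4-diethoxybutyl)-9-borabicyclo[3.3.1]nonane | CCOC(CCCB1C2CCCC1CCC2)OCC | intermediate
5 | 2-(4,4-diethoxybutyl)-3-methylcyclopent-2-en-1-one | CCOC(CCCC1=C(C)CCC1=O)OCC | intermediate
6 | (1R)-2-(4,4-diethoxybutyl)-3-methylcyclopent-2-en-1-ol | O[C@@H]1CCC(C)=C1CCCC(OCC)OCC | intermediate
7 | (1R)-2-(4,4-diethoxybutyl)-3-methylcyclopent-2-en-1-yl N,N-di(propan-2-yl)carbamate | CC(C)N(C(C)C)C(=O)O[C@@H]1CCC(C)=C1CCCC(OCC)OCC | intermediate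
8 | α-lithiated carbamate (Li in place of H on the carbinol carbon of 7, configuration retained) | [Li][C@@]1(OC(=O)N(C(C)C)C(C)C)CCC(C)=C1CCCC(OCC)OCC | intermediate
9 | lithium isopropyl(pinacolato)borate complex of 8 (boron on the former C–Li position) | CC(C)[B-]1(OC(C)(C)C(C)(C)O1)[C@@]2(OC(=O)N(C(C)C)C(C)C)CCC(C)=C2CCCC(OCC)OCC.[Li+] | intermediate
10 | 2-[(1R)-2-(4,4-diethoxybutyl)-3-methyl-1-(propan-2-yl)cyclopent-2-en-1-yl]-4,4,5,5-tetramethyl-1,3,2-dioxaborolane | CC1(C)OB([C@]2(C(C)C)CCC(C)=C2CCCC(OCC)OCC)OC1(C)C | intermediate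
11 | (1S)-2-(4,4-diethoxybutyl)-3-methyl-1-(propan-2-yl)cyclopent-2-en-1-ol | O[C@]1(C(C)C)CCC(C)=C1CCCC(OCC)OCC | intermediate
12 | (1S)-2-(4,4-diethoxybutyl)-3-methyl-1-(propan-2-yl)cyclopent-2-en-1-yl 2-(phenylsulfinyl)ethyl ether (both sulfur epimers) | O=S(CCO[C@]1(C(C)C)CCC(C)=C1CCCC(OCC)OCC)c1ccccc1 | intermediate
13 | (1S)-2-(4,4-diethoxybutyl)-1-(ethenyloxy)-3-methyl-1-(propan-2-yl)cyclopent-2-ene | C=CO[C@]1(C(C)C)CCC(C)=C1CCCC(OCC)OCC | intermediate
14 | 2-[(1R)-2-(4,4-diethoxybutyl)-1-methyl-3-(propan-2-yl)cyclopent-2-en-1-yl]acetaldehyde | O=CC[C@@]1(C)CCC(C(C)C)=C1CCCC(OCC)OCC | intermediate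
15 | 4-[(5R)-5-methyl-5-(2-oxoethyl)-2-(propan-2-yl)cyclopent-1-en-1-yl]butanal | O=CC[C@@]1(C)CCC(C(C)C)=C1CCCC=O | intermediate
16 | (3aR)-3a-methyl-1-(propan-2-yl)-2,3,3a,4,7,8-hexahydroazulene-6-carbaldehyde | O=CC1=CC[C@@]2(C)CCC(C(C)C)=C2CC1 | intermediate
17 | [(3aR)-3a-methyl-1-(propan-2-yl)-2,3,3a,4,7,8-hexahydroazulen-6-yl]methanol | OCC1=CC[C@@]2(C)CCC(C(C)C)=C2CC1 | intermediate
18 | 4-hydroxy-3-methoxybenzoic acid (vanillic acid) | COc1cc(C(=O)O)ccc1O | starting material
19 | [(3aR)-3a-methyl-1-(propan-2-yl)-2,3,3a,4,7,8-hexahydroazulen-6-yl]methyl 4-hydroxy-3-methoxybenzoate | COc1cc(C(=O)OCC2=CC[C@@]3(C)CCC(C(C)C)=C3CC2)ccc1O | target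

**Step count**

Total step count: 9. Longest linear sequence: 9 steps (1 → 19); 3 and 18 are purchased.

**Steps most likely to fail**

Step 7. The aldol stage may enolise on the wrong aldehyde (C10 attacking C14) or oligomerise instead of closing the seven-membered ring, and ionisation of the tertiary allylic ether before the [3,3] shift would erode the chirality transfer. The fallback keeps the Claisen shift for C1–C10 but closes C8=C9 by metathesis. It sets out from 14, isolated after the thermal stage. Wittig methylenation (Ph3P=CH2 from Ph3PCH3Br and KN(SiMe3)2, THF, 0 °C) should give (5R)-1-(4,4-diethoxybutyl)-5-methyl-5-(prop-2-en-1-yl)-2-(propan-2-yl)cyclopent-1-ene F1. Aqueous HCl in THF should then give 4-[(5R)-5-methyl-5-(prop-2-en-1-yl)-2-(propan-2-yl)cyclopent-1-en-1-yl]butanal F2. Amine-catalysed α-methylenation (aqueous formaldehyde, pyrrolidine, propionic acid, iPrOH, 45 °C) should give 2-methylidene-4-[(5R)-5-methyl-5-(prop-2-en-1-yl)-2-(propan-2-yl)cyclopent-1-en-1-yl]butanal F3. Reduction with NaBH4 and CeCl3·7H2O should give 2-methylidene-4-[(5R)-5-methyl-5-(prop-2-en-1-yl)-2-(propan-2-yl)cyclopent-1-en-1-yl]butan-1-ol F4. Ring-closing metathesis with second-generation Grubbs catalyst, RuCl2(=CHPh)(H2IMes)(PCy3), in CH2Cl2 at 40 °C should close C8=C9, and the route is rejoined at 17.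

Step 5. Formation of the boronate complex from the hindered secondary boronic ester may be slow or reversible, borylation may occur at C1 instead of C4, and the lithiated carbamate may lose configuration before the 1,2-shift. The fallback sets out from 5 and omits steps 3 and 4. Addition of iPrMgCl in the presence of CeCl3 (THF, −78 °C) should give racemic 2-(4,4-diethoxybutyl)-3-methyl-1-(propan-2-yl)cyclopent-2-en-1-ol F5. Separation of the enantiomers by preparative chromatography on a chiral stationary phase should give 11 beside the unwanted (1R)-2-(4,4-diethoxybutyl)-3-methyl-1-(propan-2-yl)cyclopent-2-en-1-ol F6. The route is rejoined at 11.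

Step 6. The oxa-Michael addition of the hindered tertiary alkoxide may stay incomplete or revert, and the tertiary allylic oxygen may be lost by elimination. The fallback sets out from 11 and uses transfer vinylation with vinyl acetate ([Ir(cod)Cl]2, Na2CO3, toluene, 100 °C), which should give the vinyl ether 13 directly. The route is rejoined at 13, which enters step 7 at the Claisen stage; no new compound is made.

**Further compounds**

F1 | step 7 | (5R)-1-(4,4-diethoxybutyl)-5-methyl-5-(prop-2-en-1-yl)-2-(propan-2-yl)cyclopent-1-ene | C=CC[C@@]1(C)CCC(C(C)C)=C1CCCC(OCC)OCC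
F2 | step 7 | 4-[(5R)-5-methyl-5-(prop-2-en-1-yl)-2-(propan-2-yl)cyclopent-1-en-1-yl]butanal | C=CC[C@@]1(C)CCC(C(C)C)=C1CCCC=O
F3 | step 7 | 2-methylidene-4-[(5R)-5-methyl-5-(prop-2-en-1-yl)-2-(propan-2-yl)cyclopent-1-en-1-yl]butanal | C=CC[C@@]1(C)CCC(C(C)C)=C1CCC(=C)C=O
F4 | step 7 | 2-methylidene-4-[(5R)-5-methyl-5-(prop-2-en-1-yl)-2-(propan-2-yl)cyclopent-1-en-1-yl]butan-1-ol | C=CC[C@@]1(C)CCC(C(C)C)=C1CCC(=C)CO
F5 | step 5 | racemic 2-(4,4-diethoxybutyl)-3-methyl-1-(propan-2-yl)cyclopent-2-en-1-ol | OC1(C(C)C)CCC(C)=C1CCCC(OCC)OCC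
F6 | step 5 | (1R)-2-(4,4-diethoxybutyl)-3-methyl-1-(propan-2-yl)cyclopent-2-en-1-ol | O[C@@]1(C(C)C)CCC(C)=C1CCCC(OCC)OCC
F0 | step 6 | none | none
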